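**Plan**

- Retrosynthesis: the C3–OMe bond is cut back to C3–I and the 5-OH to its tosylate. O1–C2 and C3–I are then cut together, opening the pyranone to an o-methoxyaryl alkynyl ketone. The ketone–alkyne bond (C4–C3) is cut to an aryl aldehyde plus 2-ethynylanisole, and the C4a–C4 bond to 3,4,5-trimethoxyphenol.
- Forward: ortho-formylation, tosylation, acetylide addition and oxidation join the chain. The pyranone is the only ring formed (step 5); both benzene rings are bought. Iodine is then exchanged for methoxide while the 5-OH is unmasked.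
- Enabling feature: the tetrasubstituted C2=C3 enol ether of the pyranone ring (O1 on C2, OMe on C3) is at the oxidation level of an alkyne, so C3 can accept I+ while O1 adds to C2.
- Of the two oxygens ortho to the ketone, the one beside the future 8-OMe enters as a methyl ether and becomes O1 with loss of MeCl. The other enters as a sulfonate ester, which cannot cyclise and is released at the end as the 5-OH, so no selective demethylation is needed.
- Stereochemistry: the target has no stereogenic element. The carbinol centre of the propargylic alcohol is formed racemic and erased by oxidation.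

Key step: step 5

Remark: the target SMILES contains no stereocentre and no configurationally stable axis, so the compound is achiral and nothing has to be controlled to obtain it as drawn.

**Route**

Step 1
Reactants: 1 3,4,5-trimethoxyphenol
Product: 2 6-hydroxy-2,3,4-trimethoxybenzaldehyde
Conditions: (CH2O)n, MgCl2, Et3N, MeCN, reflux; then 1 M HCl
Reagents that add atoms: paraformaldehyde (as formaldehyde), C=O
Why: Magnesium-phenoxide-directed ortho-formylation (Casnati–Skattebøl) places CHO only ortho to the OH, and the two ortho positions of the symmetrical phenol are equivalent, so a single aldehyde should result.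

Step 2
Reactants: 2 6-hydroxy-2,3,4-trimethoxybenzaldehyde
Product: 3 2-formyl-3,4,5-trimethoxyphenyl 4-methylbenzenesulfonate
Conditions: TsCl, Et3N, DMAP (cat.), CH2Cl2, 0 °C → rt
Reagents that add atoms: p-toluenesulfonyl chloride, Cc1ccc(cc1)S(=O)(=O)Cl
Why: O-sulfonylation of the phenol gives an aryl sulfonate whose oxygen is non-nucleophilic in step 5 and which, unlike an ester or carbonate, should not migrate to the alkoxide formed in step 3.

Step 3
Reactants: 3 2-formyl-3,4,5-trimethoxyphenyl 4-methylbenzenesulfonate; 4 2-ethynylanisole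
Product: 6 rac-2-[1-hydroxy-3-(2-methoxyphenyl)prop-2-yn-1-yl]-3,4,5-trimethoxyphenyl 4-methylbenzenesulfonate, via lithium (2-methoxyphenyl)acetylide 5 (not isolated)
Conditions: 4, n-BuLi, THF, −78 °C; then 3, −78 → −40 °C; sat. NH4Cl
Reagents that add atoms: none
Why: 1,2-Addition of a lithium acetylide to a non-enolisable aryl aldehyde; the aryl tosylate should be inert to the weakly basic acetylide at low temperature, and the new carbinol centre is formed racemic because it is removed in step 4.

Step 4
Reactants: 6 rac-2-[1-hydroxy-3-(2-methoxyphenyl)prop-2-yn-1-yl]-3,4,5-trimethoxyphenyl 4-methylbenzenesulfonate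
Product: 7 2-[3-(2-methoxyphenyl)prop-2-ynoyl]-3,4,5-trimethoxyphenyl 4-methylbenzenesulfonate
Conditions: activated MnO2 (excess), CH2Cl2, rt
Reagents that add atoms: none
Why: MnO2 oxidation of a benzylic, propargylic alcohol to the conjugated ynone under neutral conditions that leave the sulfonate and the acid-sensitive carbinol precursor untouched.

Step 5
Reactants: 7 2-[3-(2-methoxyphenyl)prop-2-ynoyl]-3,4,5-trimethoxyphenyl 4-methylbenzenesulfonate
Product: 9 3-iodo-7,8-dimethoxy-2-(2-methoxyphenyl)-4-oxo-4H-chromen-5-yl 4-methylbenzenesulfonate, via O-methyl oxonium chloride 8 (not isolated)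
Conditions: ICl (1.2 equiv), CH2Cl2, −78 °C → rt; aq. Na2S2O3
Reagents that add atoms: iodine monochloride, ClI
Why: ICl forms an iodonium on the ynone triple bond, with positive charge building at the alkyne carbon that bears the 2-methoxyphenyl group (future C2); the oxygen of the methoxy group ortho to the ketone and beside the future 8-OMe attacks that carbon anti to iodine to give oxonium 8, and chloride removes the O-methyl group by SN2 as MeCl, leaving O1–C2 and C3–I in place. The closest known reaction is the ICl-induced cyclization of 2-methoxyaryl alkynyl ketones to 3-iodochromones. The pyranone ring closes by 6-endo-dig O-attack, and no stereocentre is formed. Three selectivities are needed: which ortho oxygen closes, 6-endo versus 5-exo (aurone) closure, and the ketone-side methoxy versus the anisole oxygen of the alkyne-side ring. The first is secured because the other ortho oxygen is a sulfonate ester and not nucleophilic, which fixes the 5-oxy-7,8-dimethoxy pattern; the second by electrophilic activation together with the cation-stabilising aryl group at the alkyne terminus, which directs oxygen to C2; the third because the anisole oxygen could only reach the carbon next to the carbonyl (5-endo, benzofuran), where no positive charge develops. Ring iodination should be held back by the low temperature and by the deactivating sulfonate beside the only free position of the ketone-side ring.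

Step 6
Reactants: 9 3-iodo-7,8-dimethoxy-2-(2-methoxyphenyl)-4-oxo-4H-chromen-5-yl 4-methylbenzenesulfonate
Product: 11 5-hydroxy-3,7,8,2'-tetramethoxyflavone, via sodium 3-iodo-5-oxidoflavone 10 (not isolated)
Conditions: NaOMe (6 equiv), MeOH/toluene, 40 °C; then CuI (20 mol %), 1,10-phenanthroline (40 mol %), 90 °C (sealed tube); 1 M HCl
Reagents that add atoms: sodium methoxide, C[O-].[Na+]
Why: Methoxide first removes the sulfonyl group from the electron-poor aryl tosylate by S–O cleavage (the methyl tosylate formed is destroyed by excess methoxide), and copper(I)/phenanthroline-catalysed Ullmann-type C–O coupling, the reaction used to turn iodoflavones into methoxyflavones with NaOMe, then replaces the C3 iodide by methoxide, the chelated 5-phenolate being too poor a nucleophile to compete.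

**Compound list**

1 | 3,4,5-trimethoxyphenol | COc1cc(O)cc(OC)c1OC | starting material
2 | 6-hydroxy-2,3,4-trimethoxybenzaldehyde | O=Cc1c(O)cc(OC)c(OC)c1OC | intermediate
3 | 2-formyl-3,4,5-trimethoxyphenyl 4-methylbenzenesulfonate | O=Cc1c(OS(=O)(=O)c2ccc(C)cc2)cc(OC)c(OC)c1OC | intermediate
4 | 2-ethynylanisole (1-ethynyl-2-methoxybenzene) | COc1ccccc1C#C | starting material
5 | lithium (2-methoxyphenyl)acetylide | COc1ccccc1C#[C-].[Li+] | intermediate (not isolated)
6 | rac-2-[1-hydroxy-3-(2-methoxyphenyl)prop-2-yn-1-yl]-3,4,5-trimethoxyphenyl 4-methylbenzenesulfonate (racemic carbinol) | COc1ccccc1C#CC(O)c1c(OS(=O)(=O)c2ccc(C)cc2)cc(OC)c(OC)c1OC | intermediate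
7 | 2-[3-(2-methoxyphenyl)prop-2-ynoyl]-3,4,5-trimethoxyphenyl 4-methylbenzenesulfonate | COc1ccccc1C#CC(=O)c1c(OS(=O)(=O)c2ccc(C)cc2)cc(OC)c(OC)c1OC | intermediate
8 | 3-iodo-7,8-dimethoxy-2-(2-methoxyphenyl)-1-methyl-4-oxo-5-(tosyloxy)-4H-chromen-1-ium chloride | C[O+]1C(c2ccccc2OC)=C(I)C(=O)c2c(OS(=O)(=O)c3ccc(C)cc3)cc(OC)c(OC)c21.[Cl-] | intermediate (not isolated)
9 | 3-iodo-7,8-dimethoxy-2-(2-methoxyphenyl)-4-oxo-4H-chromen-5-yl 4-methylbenzenesulfonate | COc1ccccc1-c1oc2c(OC)c(OC)cc(OS(=O)(=O)c3ccc(C)cc3)c2c(=O)c1I | intermediate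
10 | sodium 3-iodo-7,8-dimethoxy-2-(2-methoxyphenyl)-4-oxo-4H-chromen-5-olate | COc1ccccc1-c1oc2c(OC)c(OC)cc([O-])c2c(=O)c1I.[Na+] | intermediate (not isolated)
11 | 5-hydroxy-3,7,8-trimethoxy-2-(2-methoxyphenyl)-4H-chromen-4-one (5-hydroxy-3,7,8,2'-tetramethoxyflavone) | COc1ccccc1-c1oc2c(OC)c(OC)cc(O)c2c(=O)c1OC | target

**Summary**

Total step count: 6. Longest linear sequence: 6 steps (1 → 11); 4 is used as bought.

**Steps most likely to fail**

1. Step 6. Hydride transfer from methoxide at copper could remove the iodine without C–O bond formation. Methoxide addition at C2 with opening of the pyranone could outrun the coupling. The transient methyl tosylate could also methylate the 5-phenolate. Fallback, setting out from 9 and returning at 11: Pd-catalysed Miyaura borylation (B2pin2, PdCl2(dppf), KOAc, dioxane, 80 °C) should give the boronate 7,8-dimethoxy-2-(2-methoxyphenyl)-4-oxo-3-(4,4,5,5-tetramethyl-1,3,2-dioxaborolan-2-yl)-4H-chromen-5-yl 4-methylbenzenesulfonate F1. Oxidation (NaBO3·4H2O, THF/H2O, rt) should give the flavonol 3-hydroxy-7,8-dimethoxy-2-(2-methoxyphenyl)-4-oxo-4H-chromen-5-yl 4-methylbenzenesulfonate F2. O-Methylation (MeI, K2CO3, acetone) should give 3,7,8-trimethoxy-2-(2-methoxyphenyl)-4-oxo-4H-chromen-5-yl 4-methylbenzenesulfonate F3. Tosylate cleavage (KOH, MeOH/H2O, 50 °C, then acid) then leads to 11.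

2. Step 5. The twisted, doubly flanked methoxy oxygen may attack too slowly, so that ICl merely adds across the triple bond or iodinates an arene ring. Fallback, setting out from 3 and returning at 9, in which O1 is delivered as a free phenol: chelation-controlled cleavage of the only methoxy group ortho to the aldehyde (BCl3, CH2Cl2, −78 → 0 °C) should give 2-formyl-3-hydroxy-4,5-dimethoxyphenyl 4-methylbenzenesulfonate F4. Addition of 2.2 equiv of acetylide 5 (THF, −78 °C; the first equivalent deprotonates the phenol) should give rac-3-hydroxy-2-[1-hydroxy-3-(2-methoxyphenyl)prop-2-yn-1-yl]-4,5-dimethoxyphenyl 4-methylbenzenesulfonate F5. MnO2 oxidation should give the o-hydroxyaryl ynone 3-hydroxy-4,5-dimethoxy-2-[3-(2-methoxyphenyl)prop-2-ynoyl]phenyl 4-methylbenzenesulfonate F6. Iodocyclization of F6 (ICl, CH2Cl2, −78 °C), in which the phenol is the only oxygen able to close, with loss of a proton instead of a methyl group, leads to 9.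

3. Step 3. The sulfonyl group could transfer to the newly formed benzylic alkoxide, or the acetylide could attack at sulfur; either would unmask a phenoxide beside an easily ionised carbinol. Fallback, setting out from 2 and returning at 6, in which the C–C bond is made before the sulfonate is installed: addition of 2.2 equiv of acetylide 5 to the free phenol aldehyde 2 (THF, −78 → 0 °C) should give rac-2-[1-hydroxy-3-(2-methoxyphenyl)prop-2-yn-1-yl]-3,4,5-trimethoxyphenol F7. Chemoselective sulfonylation of the phenolic oxygen (TsCl, K2CO3, acetone, 0 °C → rt) then gives 6.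

**Further compounds**

F1 | step 6 | 7,8-dimethoxy-2-(2-methoxyphenyl)-4-oxo-3-(4,4,5,5-tetramethyl-1,3,2-dioxaborolan-2-yl)-4H-chromen-5-yl 4-methylbenzenesulfonate | COc1ccccc1-c1oc2c(OC)c(OC)cc(OS(=O)(=O)c3ccc(C)cc3)c2c(=O)c1B1OC(C)(C)C(C)(C)O1
F2 | step 6 | 3-hydroxy-7,8-dimethoxy-2-(2-methoxyphenyl)-4-oxo-4H-chromen-5-yl 4-methylbenzenesulfonate | COc1ccccc1-c1oc2c(OC)c(OC)cc(OS(=O)(=O)c3ccc(C)cc3)c2c(=O)c1O
F3 | step 6 | 3,7,8-trimethoxy-2-(2-methoxyphenyl)-4-oxo-4H-chromen-5-yl 4-methylbenzenesulfonate | COc1ccccc1-c1oc2c(OC)c(OC)cc(OS(=O)(=O)c3ccc(C)cc3)c2c(=O)c1OC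
F4 | step 5 | 2-formyl-3-hydroxy-4,5-dimethoxyphenyl 4-methylbenzenesulfonate | O=Cc1c(O)c(OC)c(OC)cc1OS(=O)(=O)c1ccc(C)cc1
F5 | step 5 | rac-3-hydroxy-2-[1-hydroxy-3-(2-methoxyphenyl)prop-2-yn-1-yl]-4,5-dimethoxyphenyl 4-methylbenzenesulfonate | COc1ccccc1C#CC(O)c1c(O)c(OC)c(OC)cc1OS(=O)(=O)c1ccc(C)cc1
F6 | step 5 | 3-hydroxy-4,5-dimethoxy-2-[3-(2-methoxyphenyl)prop-2-ynoyl]phenyl 4-methylbenzenesulfonate | COc1ccccc1C#CC(=O)c1c(O)c(OC)c(OC)cc1OS(=O)(=O)c1ccc(C)cc1
F7 | step 3 | rac-2-[1-hydroxy-3-(2-methoxyphenyl)prop-2-yn-1-yl]-3,4,5-trimethoxyphenol | COc1ccccc1C#CC(O)c1c(O)cc(OC)c(OC)c1OC
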